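**Retrosynthetic overview**

1. Target ← acetylation of the cis-2,3-diol ← ring A adjusted on the finished trans-decalin (1-en-3-ol → enone → conjugate reduction/enolate hydroxylation → equatorial hydride attack); C12–C15 ← propargylation at C11, then Zr/Al carbometalation–carboxylation.
2. Decalin core ← one-flask Ireland–Claisen/ring-closing metathesis of a monocyclic ring A cyclohex-2-enyl 3-methylbut-2-enoate: the [3,3] shift makes C9–C10, then ring B is closed by the C7=C8 bond (allyl on C5 + isopropenyl on C9).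
3. Enabling feature: in ring B, C7 is a CH and C8 carries only C17 (CH3) and C9, while C9 carries the one-carbon C11 next to quaternary C10 of ring A; cut at C7=C8 this is a lavandulyl unit (isopropenyl + carboxyl on one CH), the signature of a senecioate dienolate Claisen onto C10 across C2–C1=C10.
4. Stereochemistry: one reagent-set carbinol (C1) is relayed around ring A by two suprafacial [3,3] shifts (C1–O → C5, then C2–O → C10 and C9); C2 and C3 are set last on the rigid decalin.
5. Ring order: ring A is the purchased cyclohexenone; ring B is formed in the key step.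

Key step: step 8

Remark: 2,4,4-trimethylcyclohex-2-en-1-one is taken as purchasable; in the explanations and in drimane/labdane-type names, atoms carry the numbers they have in the target (ring A C1–C5, C10; ring B C5–C10; C17 on C8; C18/C19 on C4; C20 on C10; side chain C11–C16).

**Route**

Step 1
Reactants: 1 2,4,4-trimethylcyclohex-2-en-1-one
Product: 2 (1S)-2,4,4-trimethylcyclohex-2-en-1-ol
Conditions: (R)-2-methyl-CBS-oxazaborolidine (10 mol %), BH3·SMe2, THF, −20 °C; MeOH, then aqueous work-up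
Reagents that add atoms: none
Why: Corey–Bakshi–Shibata reduction, in which the α-methyl-substituted alkenyl side acts as the large group, so the (R)-catalyst should deliver hydride to give the (S)-carbinol, the only stereocentre set by a chiral reagent.

Step 2
Reactants: 2 (1S)-2,4,4-trimethylcyclohex-2-en-1-ol
Product: 4 2-[(1R)-2,6,6-trimethylcyclohex-2-en-1-yl]acetaldehyde, via vinyl ether 3 (not isolated)
Conditions: ethyl vinyl ether, Hg(OAc)2 (cat.), reflux; concentrate; then decalin, 190 °C (sealed tube)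
Reagents that add atoms: ethyl vinyl ether, C=COCC
Why: transvinylation followed by a thermal Claisen rearrangement through a chair transition state should transfer the C1–O chirality suprafacially to C5 (new C5–C6 bond on the face the oxygen occupied) and move the alkene to C1=C10.

Step 3
Reactants: 4 2-[(1R)-2,6,6-trimethylcyclohex-2-en-1-yl]acetaldehyde
Product: 5 (6R)-1,5,5-trimethyl-6-(prop-2-en-1-yl)cyclohex-1-ene
Conditions: Ph3PCH3Br, KN(SiMe3)2, THF, 0 °C; add 4 at −78 °C → rt
Reagents that add atoms: methyltriphenylphosphonium bromide, C[P+](c1ccccc1)(c1ccccc1)c1ccccc1.[Br-]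
Why: Wittig methylenation of an unhindered aldehyde whose α-carbon is a CH2 (no epimerisable centre) should give the allyl group whose internal carbon is C7.

Step 4
Reactants: 5 (6R)-1,5,5-trimethyl-6-(prop-2-en-1-yl)cyclohex-1-ene
Product: 6 (4R)-3,5,5-trimethyl-4-(prop-2-en-1-yl)cyclohex-2-en-1-one
Conditions: Rh2(cap)4 (dirhodium tetracaprolactamate, 1 mol %), t-BuOOH, K2CO3, CH2Cl2, rt
Reagents that add atoms: tert-butyl hydroperoxide, CC(C)(C)OO
Why: catalytic allylic oxidation with t-BuOOH is selective for the ring allylic CH2 of a 1-methylcyclohexene (C2, at the CH end of C1=C10), as in α-ionone-type oxidations, while acyclic terminal alkenes are poor substrates.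

Step 5
Reactants: 6 (4R)-3,5,5-trimethyl-4-(prop-2-en-1-yl)cyclohex-2-en-1-one
Product: 9 (4S,6R)-6-{[tert-butyl(dimethyl)silyl]oxy}-3,5,5-trimethyl-4-(prop-2-en-1-yl)cyclohex-2-en-1-one, via potassium dienolate 7 (not isolated), via potassium alkoxide 8 (not isolated)
Conditions: KN(SiMe3)2, THF, −78 °C; 2-(benzenesulfonyl)-3-phenyloxaziridine, −78 °C; then t-BuMe2SiOTf, −78 → 0 °C
Reagents that add atoms: 2-(benzenesulfonyl)-3-phenyloxaziridine, O=S(=O)(N1OC1c1ccccc1)c1ccccc1; tert-butyldimethylsilyl trifluoromethanesulfonate, CC(C)(C)[Si](C)(C)OS(=O)(=O)C(F)(F)F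
Why: kinetic deprotonation gives the cross-conjugated α′-enolate at C3, and oxaziridine hydroxylation with in situ silylation should place the silyloxy group equatorial and trans to the C5 allyl group (also the thermodynamic epimer); this fixes the later ring A carbonyl at C3 without any allylic C–H oxidation.

Step 6
Reactants: 9 (4S,6R)-6-{[tert-butyl(dimethyl)silyl]oxy}-3,5,5-trimethyl-4-(prop-2-en-1-yl)cyclohex-2-en-1-one
Product: 10 (1S,4S,6R)-6-{[tert-butyl(dimethyl)silyl]oxy}-3,5,5-trimethyl-4-(prop-2-en-1-yl)cyclohex-2-en-1-ol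
Conditions: Li[s-Bu3BH] (L-Selectride), THF, −78 °C; aq. NaOH work-up
Reagents that add atoms: none
Why: the bulky hydride cannot add conjugatively to the β,β-disubstituted enone and should attack the carbonyl from the equatorial direction, anti to the axial C4 methyl, giving the pseudoaxial C2 alcohol cis to the silyloxy group and trans to the C5 allyl group.

Step 7
Reactants: 10 (1S,4S,6R)-6-{[tert-butyl(dimethyl)silyl]oxy}-3,5,5-trimethyl-4-(prop-2-en-1-yl)cyclohex-2-en-1-ol; 11 3-methylbut-2-enoyl chloride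
Product: 12 (1S,4S,6R)-6-{[tert-butyl(dimethyl)silyl]oxy}-3,5,5-trimethyl-4-(prop-2-en-1-yl)cyclohex-2-en-1-yl 3-methylbut-2-enoate
Conditions: pyridine, DMAP (cat.), CH2Cl2, 0 °C → rt
Reagents that add atoms: none
Why: DMAP-catalysed acylation of the secondary allylic alcohol by the acid chloride.

Step 8
Reactants: 12 (1S,4S,6R)-6-{[tert-butyl(dimethyl)silyl]oxy}-3,5,5-trimethyl-4-(prop-2-en-1-yl)cyclohex-2-en-1-yl 3-methylbut-2-enoate
Product: 16 (3S,5S,9R,10R)-3-{[tert-butyl(dimethyl)silyl]oxy}drima-1,7-dien-11-oic acid, via silyl ketene acetal 13 (not isolated), via monocyclic silyl ester 14 (not isolated), via bicyclic silyl ester 15 (not isolated)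
Conditions: KN(SiMe3)2, Me3SiCl, toluene–THF, −78 → 80 °C; then dilute with toluene, second-generation Hoveyda–Grubbs catalyst RuCl2(H2IMes)(=CH–C6H4-2-O-i-Pr) (5 mol %), 80 °C; 1 M HCl work-up
Reagents that add atoms: none
Why: KN(SiMe3)2 removes a γ-hydrogen of the 3-methylbut-2-enoate and Me3SiCl traps the dienolate as the (Z)-silyl ketene acetal 13, which undergoes an Ireland–Claisen [3,3] shift across O–C2–C1=C10 (new C9–C10 bond, alkene moved to C1=C2) to triene 14; the ruthenium alkylidene added to the same flask then joins the allyl CH (C7) to the isopropenyl carbon (C8) and expels ethene. The closest known reaction types are the deconjugative ester-enolate Claisen of allyl 3-methylbut-2-enoates (the lavandulyl construction) and ring-closing metathesis of a mono- with a 1,1-disubstituted alkene to a trisubstituted cyclohexene, run consecutively in one flask because KCl, HN(SiMe3)2 and the silyl ester should not bind the catalyst. Ring B is closed as a six-membered ring by [2+2]/retro-[2+2] metathesis with the new C7=C8 bond endocyclic, and the fusion is trans because the C6 and C9 arms are trans-diequatorial on ring A. C10 is controlled by suprafacial transfer from the C2–O bond (C9 enters on the face of the oxygen, anti to the C5 allyl group), and C9 by the boat-like transition state preferred by cyclohex-2-enyl esters (a chair would put the OSiMe3-bearing carbon over ring A and its C4 methyl) together with the Z geometry of 13, which places the isopropenyl group outside and H-9 over the ring. The step needs metathesis to engage only the two terminal alkenes, which is secured because the ring A alkene is a cis-disubstituted cyclohexene flanked by quaternary C10 and the silyloxy-bearing C3 and offers no productive ring closure.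

Step 9
Reactants: 16 (3S,5S,9R,10R)-3-{[tert-butyl(dimethyl)silyl]oxy}drima-1,7-dien-11-oic acid
Product: 17 (3S,5S,9R,10R)-3-{[tert-butyl(dimethyl)silyl]oxy}drima-1,7-dien-11-ol
Conditions: LiAlH4, Et2O, 0 °C → rt
Reagents that add atoms: none
Why: hydride reduction of the carboxylic acid to the primary C11 alcohol leaves the isolated alkenes and the silyl ether untouched.

Step 10
Reactants: 17 (3S,5S,9R,10R)-3-{[tert-butyl(dimethyl)silyl]oxy}drima-1,7-dien-11-ol; 18 trimethyl(prop-1-yn-1-yl)silane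
Product: 20 (3S,5S,9R,10S)-3-{[tert-butyl(dimethyl)silyl]oxy}-14-(trimethylsilyl)-15,16-dinorlabda-1,7-dien-13-yne, via triflate 19 (not isolated)
Conditions: Tf2O, 2,6-lutidine, CH2Cl2, −78 °C; then LiCH2C≡CSiMe3 (from 18, n-BuLi, THF, −78 °C), THF–HMPA, −78 → −30 °C
Reagents that add atoms: none
Why: SN2 displacement of the primary triflate by the propargylic carbanion of the silylpropyne is a standard three-carbon homologation and should install C12–C14 as a masked terminal alkyne.

Step 11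
Reactants: 20 (3S,5S,9R,10S)-3-{[tert-butyl(dimethyl)silyl]oxy}-14-(trimethylsilyl)-15,16-dinorlabda-1,7-dien-13-yne
Product: 21 (3S,5S,9R,10S)-15,16-dinorlabda-1,7-dien-13-yn-3-ol
Conditions: Bu4NF, THF, rt → 45 °C
Reagents that add atoms: none
Why: fluoride should cleave the alkynyl C–Si and the O–Si bond in one operation.

Step 12
Reactants: 21 (3S,5S,9R,10S)-15,16-dinorlabda-1,7-dien-13-yn-3-ol
Product: 23 (3S,5S,9R,10S,13E)-3-hydroxylabda-1,7,13-trien-15-oic acid, via alkenylalane 22 (not isolated)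
Conditions: AlMe3, Cp2ZrCl2 (0.5 equiv), CH2Cl2, 0 °C → rt; then n-BuLi, THF, −78 °C; CO2; aq. HCl
Reagents that add atoms: trimethylaluminium, C[Al](C)C; carbon dioxide, O=C=O
Why: Negishi carboalumination adds CH3 and Al syn across the terminal alkyne with Al at the terminus, and carboxylation of the derived alanate with retention should give the (E)-3-methyl-2-enoic acid; the di- and trisubstituted ring alkenes are inert.

Step 13
Reactants: 23 (3S,5S,9R,10S,13E)-3-hydroxylabda-1,7,13-trien-15-oic acid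
Product: 24 (5S,9R,10S,13E)-3-oxolabda-1,7,13-trien-15-oic acid
Conditions: Dess–Martin periodinane, NaHCO3, CH2Cl2, rt
Reagents that add atoms: none
Why: oxidation of the allylic alcohol gives the 1-en-3-one chemoselectively.

Step 14
Reactants: 24 (5S,9R,10S,13E)-3-oxolabda-1,7,13-trien-15-oic acid
Product: 26 (2S,5S,9R,10S,13E)-2-hydroxy-3-oxolabda-7,13-dien-15-oic acid, via lithium enolate 25 (not isolated)
Conditions: Li[s-Bu3BH] (L-Selectride), THF, −78 °C; then 2-(benzenesulfonyl)-3-phenyloxaziridine, −78 → −40 °C; aq. NH4Cl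
Reagents that add atoms: 2-(benzenesulfonyl)-3-phenyloxaziridine, O=S(=O)(N1OC1c1ccccc1)c1ccccc1
Why: hydride should add conjugatively (direct attack is blocked by the C4 gem-dimethyl group) and the resulting C2=C3 enolate should be hydroxylated on the face anti to the axial C20 and C4 methyl groups, giving the equatorial 2-hydroxy ketone.

Step 15
Reactants: 26 (2S,5S,9R,10S,13E)-2-hydroxy-3-oxolabda-7,13-dien-15-oic acid
Product: 27 (2S,3R,5S,9R,10S,13E)-2,3-dihydroxylabda-7,13-dien-15-oic acid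
Conditions: K[s-Bu3BH] (K-Selectride), THF, −78 °C; aq. NH4Cl
Reagents that add atoms: none
Why: the bulky trialkylborohydride should attack the 4,4-dimethyl-3-ketone from the equatorial direction, as in reductions of 3-oxotriterpenoids to axial 3-alcohols, giving the axial C3 hydroxyl cis to the C2 hydroxyl.

Step 16
Reactants: 27 (2S,3R,5S,9R,10S,13E)-2,3-dihydroxylabda-7,13-dien-15-oic acid
Product: 29 (2S,3R,5S,9R,10S,13E)-2,3-bis(acetyloxy)labda-7,13-dien-15-oic acid, via mixed anhydride 28 (not isolated)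
Conditions: Ac2O, pyridine, DMAP, rt → 40 °C; then THF–aq. NaHCO3, rt; acidify
Reagents that add atoms: acetic anhydride, CC(=O)OC(C)=O
Why: DMAP-catalysed acetylation should esterify both secondary hydroxyls, and the mixed carboxylic–acetic anhydride formed at C15 is hydrolysed in the bicarbonate work-up to leave the diacetoxy acid.

**Compound list**

1 | 2,4,4-trimethylcyclohex-2-en-1-one | CC1=CC(C)(C)CCC1=O | starting material
2 | (1S)-2,4,4-trimethylcyclohex-2-en-1-ol | O[C@H]1CCC(C)(C)C=C1C | intermediate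
3 | (6S)-6-(ethenyloxy)-1,3,3-trimethylcyclohex-1-ene | C=CO[C@H]1CCC(C)(C)C=C1C | intermediate
4 | 2-[(1R)-2,6,6-trimethylcyclohex-2-en-1-yl]acetaldehyde | C1=C(C)[C@H](CC=O)C(C)(C)CC1 | intermediate
5 | (6R)-1,5,5-trimethyl-6-(prop-2-en-1-yl)cyclohex-1-ene | C1=C(C)[C@H](CC=C)C(C)(C)CC1 | intermediate
6 | (4R)-3,5,5-trimethyl-4-(prop-2-en-1-yl)cyclohex-2-en-1-one | O=C1C=C(C)[C@H](CC=C)C(C)(C)C1 | intermediate
7 | potassium cross-conjugated dienolate of 6 (O–C2=C3, C1=C10) | [K+].[O-]C1=CC(C)(C)[C@@H](CC=C)C(C)=C1 | intermediate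
8 | potassium alkoxide of (4S,6R)-6-hydroxy-3,5,5-trimethyl-4-(prop-2-en-1-yl)cyclohex-2-en-1-one | O=C1C=C(C)[C@H](CC=C)C(C)(C)[C@H]1[O-].[K+] | intermediate
9 | (4S,6R)-6-{[tert-butyl(dimethyl)silyl]oxy}-3,5,5-trimethyl-4-(prop-2-en-1-yl)cyclohex-2-en-1-one | O=C1C=C(C)[C@H](CC=C)C(C)(C)[C@H]1O[Si](C)(C)C(C)(C)C | intermediate
10 | (1S,4S,6R)-6-{[tert-butyl(dimethyl)silyl]oxy}-3,5,5-trimethyl-4-(prop-2-en-1-yl)cyclohex-2-en-1-ol | O[C@H]1C=C(C)[C@H](CC=C)C(C)(C)[C@H]1O[Si](C)(C)C(C)(C)C | intermediate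
11 | 3-methylbut-2-enoyl chloride | CC(C)=CC(Cl)=O | starting material
12 | (1S,4S,6R)-6-{[tert-butyl(dimethyl)silyl]oxy}-3,5,5-trimethyl-4-(prop-2-en-1-yl)cyclohex-2-en-1-yl 3-methylbut-2-enoate | CC(C)=CC(=O)O[C@H]1C=C(C)[C@H](CC=C)C(C)(C)[C@H]1O[Si](C)(C)C(C)(C)C | intermediate
13 | (1Z)-silyl ketene acetal of 12: trimethyl{[3-methyl-1-(cyclohexenyloxy)buta-1,3-dien-1-yl]oxy}silane, isopropenyl cis to OSiMe3 | C=C(C)/C=C(/O[C@H]1C=C(C)[C@H](CC=C)C(C)(C)[C@H]1O[Si](C)(C)C(C)(C)C)O[Si](C)(C)C | intermediate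
14 | trimethylsilyl (2R)-2-[(1R,4S,6S)-4-{[tert-butyl(dimethyl)silyl]oxy}-1,5,5-trimethyl-6-(prop-2-en-1-yl)cyclohex-2-en-1-yl]-3-methylbut-3-enoate | C1=C[C@@](C)([C@H](C(=O)O[Si](C)(C)C)C(C)=C)[C@H](CC=C)C(C)(C)[C@H]1O[Si](C)(C)C(C)(C)C | intermediate
15 | trimethylsilyl (3S,5S,9R,10R)-3-{[tert-butyl(dimethyl)silyl]oxy}drima-1,7-dien-11-oate | C1=C[C@@]2(C)[C@H](C(=O)O[Si](C)(C)C)C(C)=CC[C@@H]2C(C)(C)[C@H]1O[Si](C)(C)C(C)(C)C | intermediate
16 | (3S,5S,9R,10R)-3-{[tert-butyl(dimethyl)silyl]oxy}drima-1,7-dien-11-oic acid | C1=C[C@@]2(C)[C@H](C(=O)O)C(C)=CC[C@@H]2C(C)(C)[C@H]1O[Si](C)(C)C(C)(C)C | intermediate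
17 | (3S,5S,9R,10R)-3-{[tert-butyl(dimethyl)silyl]oxy}drima-1,7-dien-11-ol | C1=C[C@@]2(C)[C@H](CO)C(C)=CC[C@@H]2C(C)(C)[C@H]1O[Si](C)(C)C(C)(C)C | intermediate
18 | trimethyl(prop-1-yn-1-yl)silane | CC#C[Si](C)(C)C | starting material
19 | (3S,5S,9R,10R)-3-{[tert-butyl(dimethyl)silyl]oxy}drima-1,7-dien-11-yl trifluoromethanesulfonate | C1=C[C@@]2(C)[C@H](COS(=O)(=O)C(F)(F)F)C(C)=CC[C@@H]2C(C)(C)[C@H]1O[Si](C)(C)C(C)(C)C | intermediate
20 | (3S,5S,9R,10S)-3-{[tert-butyl(dimethyl)silyl]oxy}-14-(trimethylsilyl)-15,16-dinorlabda-1,7-dien-13-yne | C1=C[C@@]2(C)[C@H](CCC#C[Si](C)(C)C)C(C)=CC[C@@H]2C(C)(C)[C@H]1O[Si](C)(C)C(C)(C)C | intermediate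
21 | (3S,5S,9R,10S)-15,16-dinorlabda-1,7-dien-13-yn-3-ol | C1=C[C@@]2(C)[C@H](CCC#C)C(C)=CC[C@@H]2C(C)(C)[C@H]1O | intermediate
22 | (13E)-14-(dimethylalumanyl)-3-[(dimethylalumanyl)oxy]-15-norlabda-1,7,13-triene | C1=C[C@@]2(C)[C@H](CC/C(C)=C/[Al](C)C)C(C)=CC[C@@H]2C(C)(C)[C@H]1O[Al](C)C | intermediate
23 | (3S,5S,9R,10S,13E)-3-hydroxylabda-1,7,13-trien-15-oic acid | C1=C[C@@]2(C)[C@H](CC/C(C)=C/C(=O)O)C(C)=CC[C@@H]2C(C)(C)[C@H]1O | intermediate
24 | (5S,9R,10S,13E)-3-oxolabda-1,7,13-trien-15-oic acid | O=C1C=C[C@@]2(C)[C@H](CC/C(C)=C/C(=O)O)C(C)=CC[C@@H]2C1(C)C | intermediate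
25 | dilithium salt of the C2=C3 enolate of (13E)-3-oxolabda-7,13-dien-15-oate | [Li+].[Li+].[O-]C1=CC[C@@]2(C)[C@H](CC/C(C)=C/C([O-])=O)C(C)=CC[C@@H]2C1(C)C | intermediate
26 | (2S,5S,9R,10S,13E)-2-hydroxy-3-oxolabda-7,13-dien-15-oic acid | O[C@H]1C[C@@]2(C)[C@H](CC/C(C)=C/C(=O)O)C(C)=CC[C@@H]2C(C)(C)C1=O | intermediate
27 | (2S,3R,5S,9R,10S,13E)-2,3-dihydroxylabda-7,13-dien-15-oic acid | O[C@H]1C[C@@]2(C)[C@H](CC/C(C)=C/C(=O)O)C(C)=CC[C@@H]2C(C)(C)[C@H]1O | intermediate
28 | acetic (2S,3R,5S,9R,10S,13E)-2,3-bis(acetyloxy)labda-7,13-dien-15-oic anhydride | CC(=O)O[C@H]1C[C@@]2(C)[C@H](CC/C(C)=C/C(=O)OC(C)=O)C(C)=CC[C@@H]2C(C)(C)[C@H]1OC(C)=O | intermediate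
29 | (2S,3R,5S,9R,10S,13E)-2,3-bis(acetyloxy)labda-7,13-dien-15-oic acid | CC(=O)O[C@H]1C[C@@]2(C)[C@H](CC/C(C)=C/C(=O)O)C(C)=CC[C@@H]2C(C)(C)[C@H]1OC(C)=O | target

**Summary**

Total step count: 16. Longest linear sequence: 16 steps (1 → 29; 11 and 18 are purchased).

Steps most likely to fail:

- Step 8. The rearrangement may leak through the chair-like transition state and give the C9 epimer. The congested C9–C10 bond may fail to form. The metathesis catalyst may be deactivated in the one-flask mode. Fallback, from 10 back to 17: Johnson–Claisen rearrangement of 10 (triethyl orthoacetate, cat. propionic acid, xylene, 140 °C) gives the ethyl ester F1, with C10 set and C9 still a CH2. Its lithium enolate (LiN(i-Pr)2, THF, −78 °C) is added to acetone to give the β-hydroxy ester F2. Dehydration with the Burgess reagent gives the isopropenyl ester F3, and the C9 epimers are separated at this stage if necessary. Ring-closing metathesis of isolated F3 with the second-generation Hoveyda–Grubbs catalyst gives the bicyclic ethyl ester F4. LiAlH4 reduction of F4 gives alcohol 17.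

- Step 10. The homoallylic triflate may lose triflic acid by base-induced elimination toward the conjugated 7,9(11)-diene, or substitution at the β-branched C11 may be too slow. Fallback, from 17 back to 23: 17 is converted with I2, PPh3 and imidazole into the iodide F5. F5 alkylates the softer, less basic dianion of methyl acetoacetate (NaH, then n-BuLi) at its terminal carbon to give the β-keto ester F6. NaH and ClP(O)(OEt)2 give the Z-enol phosphate F7, and Me2CuLi replaces the phosphate with retention to give the (E)-methyl ester F8. Bu4NF gives the allylic alcohol F9, and LiOH hydrolysis gives acid 23.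

- Step 15. Facial selectivity in the ketone reduction may be poor (equatorial 3-alcohol, trans-diol), or the α-hydroxy ketone may epimerise before reduction. Fallback, from 24 back to 27: conjugate reduction of 24 with Li[s-Bu3BH] and trapping of the enolate with PhNTf2 gives the enol triflate F10. Formate reduction (Pd(OAc)2, PPh3, Bu3N, HCO2H, DMF) gives the 2-ene F11. OsO4 (cat.)/NMO dihydroxylation from the face opposite the axial C20 and C4 methyl groups gives cis-diol 27 directly. The electron-poor 13-enoate and the hindered trisubstituted 7-ene are expected to react more slowly than the 2-ene.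

Further compounds
F1 | step 8 | ethyl 2-[(1R,4S,6S)-4-{[tert-butyl(dimethyl)silyl]oxy}-1,5,5-trimethyl-6-(prop-2-en-1-yl)cyclohex-2-en-1-yl]acetate | C1=C[C@@](C)(CC(=O)OCC)[C@H](CC=C)C(C)(C)[C@H]1O[Si](C)(C)C(C)(C)C
F2 | step 8 | ethyl (2S)-3-hydroxy-3-methyl-2-[(1R,4S,6S)-4-{[tert-butyl(dimethyl)silyl]oxy}-1,5,5-trimethyl-6-(prop-2-en-1-yl)cyclohex-2-en-1-yl]butanoate | C1=C[C@@](C)([C@H](C(=O)OCC)C(C)(C)O)[C@H](CC=C)C(C)(C)[C@H]1O[Si](C)(C)C(C)(C)C
F3 | step 8 | ethyl (2R)-3-methyl-2-[(1R,4S,6S)-4-{[tert-butyl(dimethyl)silyl]oxy}-1,5,5-trimethyl-6-(prop-2-en-1-yl)cyclohex-2-en-1-yl]but-3-enoate | C1=C[C@@](C)([C@H](C(=O)OCC)C(C)=C)[C@H](CC=C)C(C)(C)[C@H]1O[Si](C)(C)C(C)(C)C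
F4 | step 8 | ethyl (3S,5S,9R,10R)-3-{[tert-butyl(dimethyl)silyl]oxy}drima-1,7-dien-11-oate | C1=C[C@@]2(C)[C@H](C(=O)OCC)C(C)=CC[C@@H]2C(C)(C)[C@H]1O[Si](C)(C)C(C)(C)C
F5 | step 10 | (3S,5S,9R,10R)-3-{[tert-butyl(dimethyl)silyl]oxy}-11-iododrima-1,7-diene | C1=C[C@@]2(C)[C@H](CI)C(C)=CC[C@@H]2C(C)(C)[C@H]1O[Si](C)(C)C(C)(C)C
F6 | step 10 | methyl (3S,5S,9R,10S)-3-{[tert-butyl(dimethyl)silyl]oxy}-13-oxo-16-norlabda-1,7-dien-15-oate | C1=C[C@@]2(C)[C@H](CCC(=O)CC(=O)OC)C(C)=CC[C@@H]2C(C)(C)[C@H]1O[Si](C)(C)C(C)(C)C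
F7 | step 10 | methyl (13Z)-3-{[tert-butyl(dimethyl)silyl]oxy}-13-[(diethoxyphosphoryl)oxy]-16-norlabda-1,7,13-trien-15-oate, ring stereocentres as in 17 | C1=C[C@@]2(C)[C@H](CC/C(OP(=O)(OCC)OCC)=C/C(=O)OC)C(C)=CC[C@@H]2C(C)(C)[C@H]1O[Si](C)(C)C(C)(C)C
F8 | step 10 | methyl (3S,5S,9R,10S,13E)-3-{[tert-butyl(dimethyl)silyl]oxy}labda-1,7,13-trien-15-oate | C1=C[C@@]2(C)[C@H](CC/C(C)=C/C(=O)OC)C(C)=CC[C@@H]2C(C)(C)[C@H]1O[Si](C)(C)C(C)(C)C
F9 | step 10 | methyl (3S,5S,9R,10S,13E)-3-hydroxylabda-1,7,13-trien-15-oate | C1=C[C@@]2(C)[C@H](CC/C(C)=C/C(=O)OC)C(C)=CC[C@@H]2C(C)(C)[C@H]1O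
F10 | step 15 | (5S,9R,10S,13E)-3-{[(trifluoromethyl)sulfonyl]oxy}labda-2,7,13-trien-15-oic acid | O=S(=O)(OC1=CC[C@@]2(C)[C@H](CC/C(C)=C/C(=O)O)C(C)=CC[C@@H]2C1(C)C)C(F)(F)F
F11 | step 15 | (5R,9R,10S,13E)-labda-2,7,13-trien-15-oic acid | C1=CC[C@@]2(C)[C@H](CC/C(C)=C/C(=O)O)C(C)=CC[C@@H]2C1(C)C
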